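**Plan**

1. Numbering (daucane): C1 quaternary fusion carbon (angular CH3 = C15), C2 CH–OAc, C3 CH2, C4 C(OH)(i-Pr), C5 fusion CH, C6 CH–O-anisoyl, C7 CH2, C8 C(CH3)=, C9 =CH, C10 CH2; ring A = C1–C5, ring B = C1, C5–C10; β = face of C15.
2. Retrosynthesis: C10 methylene and C8=C9 go back to a C10 ketone (helper, later removed), the 6α-anisoate to an enol anisoate, the 2α-acetate to a C2 ketone; then C1–C5 and C8–C9 are cut together, as an intramolecular (4+3) cycloaddition of a 2-ethoxyallyl cation (C1–C10–C9) with a 2-acyloxy-1,3-diene (C5=C6(OAr)–C7=C8).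
3. Enabling feature: in the cycloheptene ring B the fusion bond C1–C5 and the bond C8–C9 separate a three-carbon unit (C1, C10, C9) from a four-carbon unit (C5–C8) whose oxygen sits on an inner carbon (C6); C2–C3–C4 of ring A is the three-atom tether, so one event closes both rings.
4. Forward: the cyclohexene of (S)-terpinen-4-ol (supplies C15, C1–C6 and the isopropyl group) is hydroxylated, opened by ozonolysis, extended at C6 (C7, C8, C14) and at C1 (C10, C9); step 8 closes rings A and B; C8–C9 is formed there as a single bond and becomes the alkene in step 10.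
5. Stereochemistry: C4 from the chiral pool; C1 in step 8 by allylic strain from a temporary 2β-silyloxy centre (set in step 1, erased in step 10); C5 by the trans closure; C6 and C2 by delivery of H2 and of hydride from the 4β-hydroxyl.

Key step: step 8

Assumption: (S)-(+)-terpinen-4-ol is used enantiomerically pure; commercial material of lower ee would first be enriched (e.g. by recrystallisation of a crystalline ester).

**Route**

Step 1
Reactants: 1 (S)-(+)-terpinen-4-ol
Product: 2 (1R,5R)-5-isopropyl-2-methylcyclohex-2-ene-1,5-diol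
Conditions: SeO2 (0.5 equiv), t-BuOOH (2 equiv), CH2Cl2, 0 °C to rt
Reagents that add atoms: SeO2, O=[Se]=O (transfers the oxygen); tert-butyl hydroperoxide, CC(C)(C)OO (restores it)
Why: Allylic hydroxylation by SeO2 (ene reaction, then [2,3]-sigmatropic shift) should occur at the ring CH2 beside the methyl-bearing alkene carbon and deliver oxygen to the face of the pseudo-axial C–H, which is syn to the axial tertiary hydroxyl when isopropyl is equatorial, so the new carbinol (later C2, a temporary control centre) is set cis to the existing one by the ring conformation.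

Step 2
Reactants: 2 (1R,5R)-5-isopropyl-2-methylcyclohex-2-ene-1,5-diol
Product: 3 bis(triethylsilyl) ether of 2
Conditions: Et3SiOTf (2.5 equiv), 2,6-lutidine, CH2Cl2, −78 to 0 °C
Reagents that add atoms: triethylsilyl trifluoromethanesulfonate, CC[Si](CC)(CC)OS(=O)(=O)C(F)(F)F
Why: Silyl triflate silylation covers the secondary and the tertiary hydroxyl, which keeps the ring-opened product from forming lactols and from losing the β-oxygen; no stereocentre is touched.

Step 3
Reactants: 3 bis(triethylsilyl) ether of 2
Product: 4 3-isopropyl-6-oxo-3,5-bis(triethylsilyloxy)heptanal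
Conditions: O3, CH2Cl2, −78 °C; then PPh3, −78 °C to rt
Reagents that add atoms: ozone, [O-][O+]=O
Why: Ozonolysis with reductive work-up cleaves the only alkene to the methyl ketone (C1 with C15) and the aldehyde (C6) without touching the two stereocentres.

Step 4
Reactants: 4 3-isopropyl-6-oxo-3,5-bis(triethylsilyloxy)heptanal
Product: 5 (E)-7-hydroxy-5-isopropyl-3,5-bis(triethylsilyloxy)dec-8-en-2-one
Conditions: (E)-1-bromoprop-1-ene (2 equiv), CrCl2 (4 equiv), NiCl2 (2 mol %), DMF, rt
Reagents that add atoms: (E)-1-bromoprop-1-ene, C/C=C/Br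
Why: Nozaki–Hiyama–Kishi coupling: the alkenylchromium reagent adds to the aldehyde and not to the ketone and keeps the E geometry of the bromide, bringing in C7, C8 and C14; the new carbinol is formed without control and is oxidised in step 6.

Step 5
Reactants: 5 (E)-7-hydroxy-5-isopropyl-3,5-bis(triethylsilyloxy)dec-8-en-2-one
Product: 6 (E)-2-ethoxy-6-isopropyl-3-methyl-4,6-bis(triethylsilyloxy)undeca-1,9-diene-3,8-diol
Conditions: ethyl vinyl ether, t-BuLi, THF, −78 to 0 °C; then 5, −78 °C; NH4Cl (aq), −78 °C
Reagents that add atoms: 1-ethoxyvinyllithium, [Li]C(=C)OCC (made in the flask from ethyl vinyl ether, C=COCC, and t-BuLi)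
Why: 1,2-Addition of the acyl anion equivalent to the methyl ketone gives the tertiary 2-ethoxyallylic alcohol that carries the three-carbon unit C1–C10–C9 (one equivalent of reagent is taken by the free hydroxyl); the new carbinol configuration is irrelevant because C1 is ionised in step 8.

Step 6
Reactants: 6 (E)-2-ethoxy-6-isopropyl-3-methyl-4,6-bis(triethylsilyloxy)undeca-1,9-diene-3,8-diol
Product: 7 (E)-10-ethoxy-9-hydroxy-6-isopropyl-9-methyl-6,8-bis(triethylsilyloxy)undeca-2,10-dien-4-one
Conditions: MnO2 (excess), CH2Cl2, rt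
Reagents that add atoms: none
Why: MnO2 oxidises only the allylic secondary alcohol, under neutral conditions that spare the acid-labile enol ether and the tertiary alcohol, to give the (E)-propenyl ketone.

Step 7
Reactants: 7 (E)-10-ethoxy-9-hydroxy-6-isopropyl-9-methyl-6,8-bis(triethylsilyloxy)undeca-2,10-dien-4-one
Product: 8 (2E,4Z)-10-ethoxy-6-isopropyl-9-methyl-6,8-bis(triethylsilyloxy)undeca-2,4,10-triene-4,9-diyl bis(4-methoxybenzoate)
Conditions: KN(SiMe3)2 (2.2 equiv), THF, −78 °C; 4-MeOC6H4COCl (2.3 equiv), −78 to 0 °C; filtration through Et3N-deactivated silica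
Reagents that add atoms: 4-methoxybenzoyl chloride, COc1ccc(cc1)C(Cl)=O
Why: Kinetic deprotonation of the alkenyl ketone at C5 gives the enolate with the tether cis to oxygen, and O-acylation (enol ester formation) turns the ketone into the 2-acyloxydiene that already carries the 6-(4-methoxybenzoate), while acylation of the tertiary alkoxide supplies the leaving group at C1.

Step 8
Reactants: 8 (2E,4Z)-10-ethoxy-6-isopropyl-9-methyl-6,8-bis(triethylsilyloxy)undeca-2,4,10-triene-4,9-diyl bis(4-methoxybenzoate)
Product: 11 2β,4β-dihydroxy-10-oxodauc-6-en-6-yl 4-methoxybenzoate, via 2-ethoxyallyl cation 9 (not isolated), via enol ether cycloadduct 10 (not isolated)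
Conditions: Me3SiOTf (1.1 equiv), 2,6-di-tert-butyl-4-methylpyridine (1.5 equiv), CH2Cl2, −78 to −40 °C; then HF·pyridine, wet THF, 0 °C to rt
Reagents that add atoms: water, O (oxygen of the C10 ketone on hydrolysis of the enol ether)
Why: Me3SiOTf ionises the tertiary allylic 4-methoxybenzoate to the 2-ethoxyallyl cation 9 (C1–C10–C9), which adds across the termini C5 and C8 of the tethered 2-acyloxy-1,3-diene to form C1–C5 and C9–C8, the C10 oxocarbenium ion loses a proton to the hindered pyridine to give enol ether 10, and HF·pyridine then removes both silyl groups and hydrolyses the enol ether to the ketone. The closest known reaction type is the intramolecular (4+3) cycloaddition of 2-alkoxyallyl cations with dienes joined through a three-atom tether, which gives bicyclo[5.3.0]decenones. Ring A closes by 5-exo attack of the diene terminus C5 on the cation terminus C1 (C5=C6 stays outside the new ring), and ring B closes as the seven-membered cycloaddition ring when C9 bonds to C8 (a 7-endo closure onto the acyloxyallyl cation in the stepwise limit). At C1 the tether lets C5 reach only the face of the planar cation on which C3 lies and allylic 1,3-strain keeps the coplanar ethoxyvinyl group (C10) beside H2, so C15 ends up cis to the 2β-silyloxy group and C10 α; at C5, C6 takes the position trans to C10 across the new bond and away from the isopropyl group on C4, which gives the trans fusion with H5 α; the methyl-bearing C8 is formed without control and is flattened in step 10. The step needs cycloaddition to outrun proton loss from the cation and closure through oxygen: low temperature and the non-nucleophilic base, the O-ethyl group (no free oxyallyl oxygen) and the (Z)-enol ester geometry (tether on the outer side of an s-cis diene) are there to secure this, and only C5 can reach C1, so the orientation is fixed.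

Step 9
Reactants: 11 2β,4β-dihydroxy-10-oxodauc-6-en-6-yl 4-methoxybenzoate
Product: 12 2β,4β-dihydroxy-10-oxodaucan-6α-yl 4-methoxybenzoate
Conditions: H2 (1 atm), [Ir(cod)(PCy3)(py)]PF6 (10 mol %), CH2Cl2, rt
Reagents that add atoms: none
Why: Hydroxyl-directed homogeneous hydrogenation: the cationic iridium centre binds the 4β- and 2β-hydroxyls and adds H2 to the β face of the C6=C7 enol ester, which sets H6 β and the ester oxygen α.

Step 10
Reactants: 12 2β,4β-dihydroxy-10-oxodaucan-6α-yl 4-methoxybenzoate
Product: 13 4β-hydroxy-2,10-dioxodauc-8-en-6α-yl 4-methoxybenzoate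
Conditions: 2-iodoxybenzoic acid (IBX, 4 equiv), 4-methoxypyridine N-oxide (4 equiv), DMSO, rt
Reagents that add atoms: none
Why: 2-Iodoxybenzoic acid oxidises the secondary C2 alcohol and dehydrogenates the C10 ketone (oxidation of its enol), which can only enolise towards C9 because C1 is quaternary, so the double bond is placed at C8=C9 and the C8 stereocentre is erased; the C2 ketone has no position at which it can be desaturated.

Step 11
Reactants: 13 4β-hydroxy-2,10-dioxodauc-8-en-6α-yl 4-methoxybenzoate
Product: 14 2α,4β,10-trihydroxydauc-8-en-6α-yl 4-methoxybenzoate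
Conditions: Me4NBH(OAc)3 (8 equiv), MeCN/AcOH (1:1), −30 to 0 °C
Reagents that add atoms: none
Why: Evans–Saksena reduction: the triacetoxyborohydride bound to the 4β-hydroxyl delivers hydride to the β face of the C2 ketone (anti-1,3-diol, 2α-OH), and the new 2-hydroxyl then directs 1,2-reduction of the C10 enone to the allylic alcohol, whose configuration is irrelevant.

Step 12
Reactants: 14 2α,4β,10-trihydroxydauc-8-en-6α-yl 4-methoxybenzoate
Product: 15 2α,10-diacetoxy-4β-hydroxydauc-8-en-6α-yl 4-methoxybenzoate
Conditions: Ac2O (5 equiv), Et3N, DMAP (0.2 equiv), CH2Cl2, 0 °C to rt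
Reagents that add atoms: acetic anhydride, CC(=O)OC(C)=O
Why: DMAP-catalysed acylation esterifies the two secondary alcohols and leaves the hindered tertiary 4-hydroxyl free; the C2 acetate is the one of the target and the C10 acetate is the allylic leaving group.

Step 13
Reactants: 15 2α,10-diacetoxy-4β-hydroxydauc-8-en-6α-yl 4-methoxybenzoate
Product: 16 2α-acetoxy-4β-hydroxydauc-8-en-6α-yl 4-methoxybenzoate
Conditions: Pd(PPh3)4 (10 mol %), NaBH4 (2 equiv), THF, rt
Reagents that add atoms: none
Why: Palladium-catalysed allylic hydrogenolysis: only the allylic C10 acetate ionises to a π-allyl complex (C10–C9–C8), and borohydride attacks its less substituted terminus C10, which keeps the trisubstituted C8=C9 alkene and leaves the other esters untouched.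

**Compound list**

1 | (S)-(+)-terpinen-4-ol, (1S)-4-methyl-1-(propan-2-yl)cyclohex-3-en-1-ol | CC1=CC[C@](O)(C(C)C)CC1 | starting material
2 | (1R,5R)-5-isopropyl-2-methylcyclohex-2-ene-1,5-diol (hydroxyls cis) | CC1=CC[C@](O)(C(C)C)C[C@H]1O | intermediate
3 | bis(triethylsilyl) ether of 2 | CC1=CC[C@](O[Si](CC)(CC)CC)(C(C)C)C[C@H]1O[Si](CC)(CC)CC | intermediate
4 | 3-isopropyl-6-oxo-3,5-bis(triethylsilyloxy)heptanal (silyloxy carbons as in 3) | CC(=O)[C@H](O[Si](CC)(CC)CC)C[C@@](O[Si](CC)(CC)CC)(C(C)C)CC=O | intermediate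
5 | (E)-7-hydroxy-5-isopropyl-3,5-bis(triethylsilyloxy)dec-8-en-2-one (C7 epimers) | CC(=O)[C@H](O[Si](CC)(CC)CC)C[C@@](O[Si](CC)(CC)CC)(C(C)C)CC(O)/C=C/C | intermediate
6 | (E)-2-ethoxy-6-isopropyl-3-methyl-4,6-bis(triethylsilyloxy)undeca-1,9-diene-3,8-diol (C3 and C8 epimers) | C=C(OCC)C(C)(O)[C@H](O[Si](CC)(CC)CC)C[C@@](O[Si](CC)(CC)CC)(C(C)C)CC(O)/C=C/C | intermediate
7 | (E)-10-ethoxy-9-hydroxy-6-isopropyl-9-methyl-6,8-bis(triethylsilyloxy)undeca-2,10-dien-4-one (C9 epimers) | C=C(OCC)C(C)(O)[C@H](O[Si](CC)(CC)CC)C[C@@](O[Si](CC)(CC)CC)(C(C)C)CC(=O)/C=C/C | intermediate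
8 | (2E,4Z)-10-ethoxy-6-isopropyl-9-methyl-6,8-bis(triethylsilyloxy)undeca-2,4,10-triene-4,9-diyl bis(4-methoxybenzoate) | C=C(OCC)C(C)(OC(=O)c1ccc(OC)cc1)[C@H](O[Si](CC)(CC)CC)C[C@@](O[Si](CC)(CC)CC)(C(C)C)/C=C(\OC(=O)c1ccc(OC)cc1)/C=C/C | intermediate
9 | 2-ethoxyallyl cation formed from 8 by loss of the tertiary 4-methoxybenzoate (not isolated) | C=C(OCC)[C+](C)[C@H](O[Si](CC)(CC)CC)C[C@@](O[Si](CC)(CC)CC)(C(C)C)/C=C(\OC(=O)c1ccc(OC)cc1)/C=C/C | intermediate
10 | 10-ethoxy-2β,4β-bis(triethylsilyloxy)dauca-6,9-dien-6-yl 4-methoxybenzoate (trans-fused; C8 methyl undefined; not isolated) | COc1ccc(C(=O)OC2=CC(C)C=C(OCC)[C@@]3(C)[C@H](O[Si](CC)(CC)CC)C[C@@](O[Si](CC)(CC)CC)(C(C)C)[C@H]23)cc1 | intermediate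
11 | 2β,4β-dihydroxy-10-oxodauc-6-en-6-yl 4-methoxybenzoate (1β-methyl, 5α-H; C8 methyl undefined) | COc1ccc(C(=O)OC2=CC(C)CC(=O)[C@@]3(C)[C@H](O)C[C@@](O)(C(C)C)[C@H]23)cc1 | intermediate
12 | 2β,4β-dihydroxy-10-oxodaucan-6α-yl 4-methoxybenzoate (C8 methyl undefined) | COc1ccc(C(=O)O[C@H]2CC(C)CC(=O)[C@@]3(C)[C@H](O)C[C@@](O)(C(C)C)[C@H]23)cc1 | intermediate
13 | 4β-hydroxy-2,10-dioxodauc-8-en-6α-yl 4-methoxybenzoate | COc1ccc(C(=O)O[C@H]2CC(C)=CC(=O)[C@@]3(C)C(=O)C[C@@](O)(C(C)C)[C@H]23)cc1 | intermediate
14 | 2α,4β,10-trihydroxydauc-8-en-6α-yl 4-methoxybenzoate (C10 epimers) | COc1ccc(C(=O)O[C@H]2CC(C)=CC(O)[C@@]3(C)[C@@H](O)C[C@@](O)(C(C)C)[C@H]23)cc1 | intermediate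
15 | 2α,10-diacetoxy-4β-hydroxydauc-8-en-6α-yl 4-methoxybenzoate (C10 epimers) | COc1ccc(C(=O)O[C@H]2CC(C)=CC(OC(C)=O)[C@@]3(C)[C@@H](OC(C)=O)C[C@@](O)(C(C)C)[C@H]23)cc1 | intermediate
16 | 2α-acetoxy-4β-hydroxydauc-8-en-6α-yl 4-methoxybenzoate | COc1ccc(C(=O)O[C@H]2CC(C)=CC[C@@]3(C)[C@@H](OC(C)=O)C[C@@](O)(C(C)C)[C@H]23)cc1 | target

**Totals and risks**

Total step count: 13. Longest linear sequence: 13 steps, from 1.

Steps most likely to fail:

1. Step 8. The cation may be lost by proton loss to an alkoxydiene before the weakly nucleophilic acyloxydiene engages it, the sequence may stop after the first bond, or the fusion may close without full facial control. The fallback closes the two rings in separate polar steps. It sets out from 7, which is silylated on both oxygens (KN(SiMe3)2, Me3SiCl) to the bis(trimethylsilyl) dienol ether F1. Catalytic Me3SiOTf at −78 °C then ionises C1, and the silyl dienol ether alkylates the cation (intramolecular Mukaiyama-type alkylation, ring A); mild acid work-up should give the trans-disposed acetyl propenoyl cyclopentane F2, in which C5 can be equilibrated next to the C6 ketone. KN(SiMe3)2 at −78 °C forms the methyl ketone enolate, which closes ring B by intramolecular Michael addition to C8; the trans arrangement makes the competing five-ring aldol closure strained. The C6 enolate so formed is trapped with 4-methoxybenzoyl chloride as the enol ester ketone F3, and HF·pyridine returns to the route at 11.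

2. Step 1. Oxygen may be transferred from the wrong face or partly at the methyl group, and the allylic alcohol may be oxidised further. The fallback sets the carbinol by reduction instead. From 1, SeO2/t-BuOOH followed by MnO2 takes all ring-oxidised material to 5-hydroxy-5-isopropyl-2-methylcyclohex-2-en-1-one F4. Chelation-controlled 1,2-reduction (Et2BOMe, NaBH4, THF/MeOH, −78 °C; hydride anti to the boron bridge between the axial hydroxyl and the carbonyl) should then give the cis-diol and return at 2.

3. Step 13. Hydride may be delivered to the tertiary allyl terminus (double bond moved to C9=C10), or the π-allyl complex may lose a β-hydrogen to a diene. The fallback removes the C10 oxygen through sulfur. It sets out from 14: MnO2 re-oxidises only the allylic alcohol to the 2α,4β-dihydroxy enone F5, acetylation (Ac2O, DMAP) gives the 2α-acetoxy enone F6, ethane-1,2-dithiol with BF3·OEt2 gives the 1,3-dithiolane F7 without moving the conjugated double bond, and deactivated Raney nickel in ethanol desulfurises it to 16.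

**Further compounds**

F1 | step 8 | bis(trimethylsilyl) derivative of 7 (trimethylsilyl dienol ether and tertiary trimethylsilyl ether) | C=C(OCC)C(C)(O[Si](C)(C)C)[C@H](O[Si](CC)(CC)CC)C[C@@](O[Si](CC)(CC)CC)(C(C)C)/C=C(\O[Si](C)(C)C)/C=C/C
F2 | step 8 | (E)-1-[2-acetyl-5-isopropyl-2-methyl-3,5-bis(triethylsilyloxy)cyclopentyl]but-2-en-1-one (acetyl and butenoyl trans) | CC(=O)[C@@]1(C)[C@H](O[Si](CC)(CC)CC)C[C@@](O[Si](CC)(CC)CC)(C(C)C)[C@@H]1C(=O)/C=C/C
F3 | step 8 | 10-oxo-2β,4β-bis(triethylsilyloxy)dauc-6-en-6-yl 4-methoxybenzoate | COc1ccc(C(=O)OC2=CC(C)CC(=O)[C@@]3(C)[C@H](O[Si](CC)(CC)CC)C[C@@](O[Si](CC)(CC)CC)(C(C)C)[C@H]23)cc1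
F4 | step 1 | (R)-5-hydroxy-5-isopropyl-2-methylcyclohex-2-en-1-one | CC1=CC[C@](O)(C(C)C)CC1=O
F5 | step 13 | 2α,4β-dihydroxy-10-oxodauc-8-en-6α-yl 4-methoxybenzoate | COc1ccc(C(=O)O[C@H]2CC(C)=CC(=O)[C@@]3(C)[C@@H](O)C[C@@](O)(C(C)C)[C@H]23)cc1
F6 | step 13 | 2α-acetoxy-4β-hydroxy-10-oxodauc-8-en-6α-yl 4-methoxybenzoate | COc1ccc(C(=O)O[C@H]2CC(C)=CC(=O)[C@@]3(C)[C@@H](OC(C)=O)C[C@@](O)(C(C)C)[C@H]23)cc1
F7 | step 13 | 1,3-dithiolane of F6 at C10 | COc1ccc(C(=O)O[C@H]2CC(C)=CC4(SCCS4)[C@@]3(C)[C@@H](OC(C)=O)C[C@@](O)(C(C)C)[C@H]23)cc1
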